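**Retrosynthetic overview**
1. The 5′-OH is added last by ortho-hydroxylation of the 4′-phenol (IBX, then dithionite); the furan ring (C2–O2′) comes from DDQ dehydrogenative cyclization of a 2′-hydroxyisoflavone.
2. The isoflavone C3–C1′ bond comes from Suzuki coupling of a 3-iodochromone with a prenylated resorcinol boronate.
3. A-ring: the chromone is built on 3,5-dimethoxy-4-methylphenol, whose single free OH must become O1, which fixes the methyl at C6; the 2H-pyran is then annulated with prenal at C8, the only free position.
4. B-ring: 4-bromoresorcinol bis-MOM ether, directed metalation/prenylation between the two oxygens, then Br→Bpin.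
5. Ring order: pyranone → 2H-pyran → (coupling) → furan.

Assumption: the target SMILES contains no stereocentre (it is achiral), so no enantiocontrol is needed. Reagents that donate non-hydrogen atoms are numbered as compounds too.

This route is designed from known reaction types and has not been run; conditions are typical literature conditions for each transformation.

**Step 1**
Reactants: 1 4-hydroxy-2,6-dimethoxybenzaldehyde
Product: 2 3,5-dimethoxy-4-methylphenol
Conditions: H2 (1 atm), 10% Pd/C, AcOH, cat. HCl, rt
Reagents that add atoms: none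
Why: Benzylic hydrogenolysis of an electron-rich aryl aldehyde (via the benzyl alcohol) gives ArCH3 and a symmetric phenol with one free OH.

**Step 2**
Reactants: 2; 3 acetic anhydride
Product: 4 1-(6-hydroxy-2,4-dimethoxy-3-methylphenyl)ethan-1-one
Conditions: Ac2O, BF3·OEt2, 90 °C; aq. NaOAc work-up
Reagents that add atoms: acetic anhydride, CC(=O)OC(C)=O
Why: O-acylation/Fries-type Friedel–Crafts acylation ortho to the OH; the two open positions are equivalent, so one isomer forms, and the BF2 chelate stops over-acylation.

**Step 3**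
Reactants: 4; 5 N,N-dimethylformamide dimethyl acetal
Product: 6 (E)-3-(dimethylamino)-1-(6-hydroxy-2,4-dimethoxy-3-methylphenyl)prop-2-en-1-one
Conditions: DMF-DMA (3 equiv), toluene, 100 °C (crude used directly)
Reagents that add atoms: DMF-DMA, COC(OC)N(C)C
Why: Condensation of the methyl ketone with the amide acetal gives the enaminone, supplying the future C2.

**Step 4**
Reactants: 6; 7 iodine
Product: 8 3-iodo-5,7-dimethoxy-6-methyl-4H-chromen-4-one
Conditions: I2 (2 equiv), MeOH, rt
Reagents that add atoms: iodine, II
Why: Gammill iodocyclization: α-iodination of the enaminone, attack of the only free ortho OH on the iminium carbon and loss of Me2NH give the 3-iodochromone with methyl unambiguously at C6.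

**Step 5**
Reactants: 8
Product: 9 5,7-dihydroxy-3-iodo-6-methyl-4H-chromen-4-one
Conditions: BBr3 (4 equiv), CH2Cl2, −78 °C → rt
Reagents that add atoms: none
Why: Lewis-acid cleavage of both aryl methyl ethers (the peri 5-OMe first, by chelation); the vinyl iodide and chromone are inert.

**Step 6**
Reactants: 9; 10 3-methylbut-2-enal (prenal)
Product: 11 5-hydroxy-3-iodo-6,8,8-trimethyl-4H,8H-pyrano[2,3-f]chromen-4-one
Conditions: prenal (2 equiv), EDDA (10–20 mol %), toluene, reflux
Reagents that add atoms: 3-methylbut-2-enal, CC(C)=CC=O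
Why: Knoevenagel-type condensation at C8 followed by oxa-6π electrocyclization of the o-quinone methide; C6 is blocked by methyl and the chelated 5-OH cannot take part, so only the angular 7,8-pyran forms.

**Step 7**
Reactants: 12 4-bromobenzene-1,3-diol (4-bromoresorcinol); 13 chloromethyl methyl ether
Product: 14 1-bromo-2,4-bis(methoxymethoxy)benzene
Conditions: MOMCl (2.5 equiv), i-Pr2NEt, CH2Cl2, 0 °C → rt
Reagents that add atoms: MOMCl, COCCl
Why: Williamson-type acetal protection; MOM is both the directing group for metalation and an acid-labile group compatible with prenyl.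

**Step 8**
Reactants: 14; 15 1-bromo-3-methylbut-2-ene (prenyl bromide)
Product: 16 1-bromo-2,4-bis(methoxymethoxy)-3-(3-methylbut-2-en-1-yl)benzene
Conditions: LDA, THF, −78 °C; CuBr·SMe2; prenyl bromide, −78 °C → rt
Reagents that add atoms: prenyl bromide, CC(C)=CCBr
Why: Directed ortho-metalation: the amide base removes the H flanked by two OMOM groups without Br–Li exchange, and the aryl-copper couples SN2 with prenyl bromide to give the linear prenyl group.

**Step 9**
Reactants: 16; 17 2-isopropoxy-4,4,5,5-tetramethyl-1,3,2-dioxaborolane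
Product: 18 2-[2,4-bis(methoxymethoxy)-3-(3-methylbut-2-en-1-yl)phenyl]-4,4,5,5-tetramethyl-1,3,2-dioxaborolane
Conditions: n-BuLi, THF, −78 °C; i-PrOBpin; → rt
Reagents that add atoms: i-PrOBpin, CC(C)OB1OC(C)(C)C(C)(C)O1
Why: Br–Li exchange at −78 °C (faster than benzylic/allylic deprotonation) and borate trapping place boron regiospecifically at the future C1′.

**Step 10**
Reactants: 11; 18
Product: 19 3-[2,4-bis(methoxymethoxy)-3-(3-methylbut-2-en-1-yl)phenyl]-5-hydroxy-6,8,8-trimethyl-4H,8H-pyrano[2,3-f]chromen-4-one
Conditions: Pd(dppf)Cl2 (5 mol %), K2CO3 (3 equiv), 1,4-dioxane/H2O 4:1, 80 °C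
Reagents that add atoms: none
Why: Suzuki–Miyaura coupling of the 3-iodochromone forms the isoflavone C3–C1′ bond; the chelated 5-OH, MOM ethers and both alkenes are tolerated.

**Step 11**
Reactants: 19
Product: 20 3-[2,4-dihydroxy-3-(3-methylbut-2-en-1-yl)phenyl]-5-hydroxy-6,8,8-trimethyl-4H,8H-pyrano[2,3-f]chromen-4-one
Conditions: 3 M HCl, MeOH/THF, 45 °C
Reagents that add atoms: none
Why: Mild acetal hydrolysis removes both MOM groups under conditions routinely survived by ortho-prenyl phenols and 2,2-dimethylchromenes.

**Step 12**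
Reactants: 20
Product: 21 5′-deoxytriquetrumone A: the benzofuro[2,3-b]chromen-4-one (coumaronochromone) with 5-OH, 6-Me, 7,8-fused 2,2-dimethyl-2H-pyran, 3′-prenyl and 4′-OH
Conditions: DDQ (1.1 equiv), dry THF, rt, quench on consumption
Reagents that add atoms: none
Why: DDQ dehydrogenative cyclization of a 2′,4′-dihydroxyisoflavone (2′-OH adds to C2, then dehydrogenation), as used for lupinalbin-type coumaronochromones; room temperature and one equivalent are chosen to outpace DDQ chromene formation at the prenyl group.

**Step 13**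
Reactants: 21; 22 2-iodoxybenzoic acid (IBX)
Product: 23 Triquetrumone A
Conditions: IBX (1.2 equiv), DMF, rt; then aq. Na2S2O4, rt (one pot)
Reagents that add atoms: IBX (oxygen donor), O=C1OI(=O)(O)c2ccccc12
Why: IBX ortho-oxygenation of the 4′-phenol to the o-quinone at C5′, its only free ortho position, followed by in-situ dithionite reduction to the catechol; the chelated 5-OH has no free ortho position and the alkenes are inert at rt.

**Compound list**
1 | 4-hydroxy-2,6-dimethoxybenzaldehyde | COc1cc(O)cc(OC)c1C=O | starting material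
2 | 3,5-dimethoxy-4-methylphenol | COc1cc(O)cc(OC)c1C | intermediate
3 | acetic anhydride | CC(=O)OC(C)=O | starting material
4 | 1-(6-hydroxy-2,4-dimethoxy-3-methylphenyl)ethan-1-one | CC(=O)c1c(O)cc(OC)c(C)c1OC | intermediate
5 | N,N-dimethylformamide dimethyl acetal | COC(OC)N(C)C | starting material
6 | (E)-3-(dimethylamino)-1-(6-hydroxy-2,4-dimethoxy-3-methylphenyl)prop-2-en-1-one | CN(C)/C=C/C(=O)c1c(O)cc(OC)c(C)c1OC | intermediate
7 | iodine | II | starting material
8 | 3-iodo-5,7-dimethoxy-6-methyl-4H-chromen-4-one | COc1cc2occ(I)c(=O)c2c(OC)c1C | intermediate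
9 | 5,7-dihydroxy-3-iodo-6-methyl-4H-chromen-4-one | Cc1c(O)cc2occ(I)c(=O)c2c1O | intermediate
10 | 3-methylbut-2-enal | CC(C)=CC=O | starting material
11 | 5-hydroxy-3-iodo-6,8,8-trimethyl-4H,8H-pyrano[2,3-f]chromen-4-one | Cc1c(O)c2c(=O)c(I)coc2c2C=CC(C)(C)Oc12 | intermediate
12 | 4-bromobenzene-1,3-diol | Oc1ccc(Br)c(O)c1 | starting material
13 | chloromethyl methyl ether | COCCl | starting material
14 | 1-bromo-2,4-bis(methoxymethoxy)benzene | COCOc1ccc(Br)c(OCOC)c1 | intermediate
15 | 1-bromo-3-methylbut-2-ene | CC(C)=CCBr | starting material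
16 | 1-bromo-2,4-bis(methoxymethoxy)-3-(3-methylbut-2-en-1-yl)benzene | CC(C)=CCc1c(OCOC)ccc(Br)c1OCOC | intermediate
17 | 2-isopropoxy-4,4,5,5-tetramethyl-1,3,2-dioxaborolane | CC(C)OB1OC(C)(C)C(C)(C)O1 | starting material
18 | 2-[2,4-bis(methoxymethoxy)-3-(3-methylbut-2-en-1-yl)phenyl]-4,4,5,5-tetramethyl-1,3,2-dioxaborolane | CC(C)=CCc1c(OCOC)ccc(B2OC(C)(C)C(C)(C)O2)c1OCOC | intermediate
19 | 3-[2,4-bis(methoxymethoxy)-3-(3-methylbut-2-en-1-yl)phenyl]-5-hydroxy-6,8,8-trimethyl-4H,8H-pyrano[2,3-f]chromen-4-one | Cc1c(O)c2c(=O)c(-c3ccc(OCOC)c(CC=C(C)C)c3OCOC)coc2c2C=CC(C)(C)Oc12 | intermediate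
20 | 3-[2,4-dihydroxy-3-(3-methylbut-2-en-1-yl)phenyl]-5-hydroxy-6,8,8-trimethyl-4H,8H-pyrano[2,3-f]chromen-4-one | Cc1c(O)c2c(=O)c(-c3ccc(O)c(CC=C(C)C)c3O)coc2c2C=CC(C)(C)Oc12 | intermediate
21 | 5′-deoxytriquetrumone A (4′-hydroxy-3′-prenyl pyranocoumaronochromone) | CC(C)=CCc1c(O)ccc2c1oc1oc3c4c(c(C)c(O)c3c(=O)c12)OC(C)(C)C=C4 | intermediate
22 | 2-iodoxybenzoic acid (IBX) | O=C1OI(=O)(O)c2ccccc12 | starting material
23 | Triquetrumone A | CC(C)=CCc1c(O)c(O)cc2c1oc1oc3c4c(c(C)c(O)c3c(=O)c12)OC(C)(C)C=C4 | target

**Totals**
Total steps: 13. Longest linear sequence: 10 (steps 1–6, then 10–13); the B-ring branch is steps 7–9.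

**Three steps most likely to fail**
1. Step 12 (DDQ cyclization). DDQ can instead oxidize the ortho-prenyl phenol to a B-ring 2,2-dimethylchromene, or over-oxidize. Fallback: a redox-neutral closure. Make the A-ring as the 3-iodo-2-(methylthio)chromone (4 with CS2/NaH then MeI; NIS), carry it through steps 5, 6 and 10, and let the acid MOM removal trigger intramolecular addition–elimination of the 2′-OH at C2 with loss of MeSH, so no oxidant meets the prenyl group.
2. Step 13 (late ortho-hydroxylation). The 4′-phenol is conjugated to the carbonyl and may react sluggishly, and the transient o-quinone sits next to the prenyl CH2. Fallback: carry O5′ from the start. Build the boronate from 5-bromo-2,4-dihydroxybenzaldehyde (MOM protection, Baeyer–Villiger/Dakin to the phenol, TIPS ether, then steps 8–9) and unveil the catechol with fluoride at the end.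
3. Step 6 (chromenylation of the 3-iodochromone). The amine catalyst may open the iodochromone, or the deactivated 7-OH may react slowly. Fallback: O-alkylate the 7-OH with 3-chloro-3-methylbut-1-yne (K2CO3, KI, cat. CuI), then run a thermal aryl propargyl ether Claisen/[1,5]-H/6π cascade (N,N-diethylaniline, 140 °C), which can only go to C8.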